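## The problem

The target 26 is a biflavonoid in which a chroman-4-one unit (rings A and C, with a 4-hydroxyphenyl ring B on C2) is joined twice to a kaempferol unit. Chromanone C2 is bonded to flavonol C8 and chromanone C3 to flavonol O7, so a dihydrofuran ring is fused both to ring C of the upper unit and to ring A of the flavonol. Chromanone C2 is a fully substituted, doubly benzylic ether carbon (O1, two aryl groups, C3), and C3 is a hemiketal carbon next to the C4 ketone; the SMILES reads as 2R,3S. A five-membered ring fused to the pyranone can only be cis, and a hemiketal can equilibrate, so C2 controls C3 and only C2 needs absolute control. Because C2 bears no hydrogen, it must be set in the step that makes it quaternary and cannot be corrected later. The flavonol has to be attached through C8 and O7 and not through the equally nucleophilic C6, a distinction that couplings of two intact flavonoids do not make reliably. The functionality is delicate: seven phenolic or enolic hydroxyls, a ring C that opens by β-elimination of O1 whenever C3 carries a hydrogen next to the ketone, and a C2–O1 bond that is a diarylmethyl ether and can be ionised by strong acid. The enabling feature is ring A of the flavonol, a 1,3,5-trioxygenated benzene whose C8 lies between the oxygen-bearing C7 and C8a with O5 para to it. That is the pattern formed when a 3-alkoxyvinylketene is annulated onto a siloxyalkyne, so an alkyne on chromanone C2 fixes the C8 attachment by mechanism and leaves kaempferol (1) to supply the whole upper unit.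

## Retrosynthesis

26 ⇒ 24 (through 25). The hemiketal bond C3–O7 and all O-benzyl and O-ethyl bonds are cut. The hemiketal is the resting state of a 3,4-dione with a phenol next to it, so no separate ring-closing step is planned: removal of the protecting groups from 24 releases the open dione 25, which closes by itself. 24 carries the dione as a 3,3-dibenzyl ketal, six phenols and the flavonol 3-OH as benzyl ethers, and flavonol O5 as the ethyl ether left by the annulation. The forward step needs a Lewis acid that removes seven benzyl groups and the chelated ethyl group without ionising C2–O1.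

24 ⇒ 23 ⇒ 20 + 21. Ring C of the flavonol is opened at O1–C2 and C2–C3 (flavonol numbering), by way of diketone 22. The Baker–Venkataraman logic with an α-benzyloxy ketone brings the 3-oxygen in at the right oxidation level. A chalcone route with Algar–Flynn–Oyamada oxidation would tend to give aurones because of the alkoxy group ortho to the ketone, and 3-hydroxylation of a flavone would add an oxidation on a very electron-rich substrate. The silyl ether on O7 is kept until ring C is closed so that only O8a can form the pyranone.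

20 ⇒ 19 ⇒ 18 ⇒ 17. The bonds C4–C3 and C4a–C4 of the flavonol are cut. The acyl group is brought in as a formyl group ortho to the free phenol, then homologated by a benzyloxymethyl anion and oxidised. A direct Friedel–Crafts acylation would not tell C4a from C6, both being flanked by two oxygens; a magnesium phenoxide directs to the only free ortho position. This leads back to 17, in which the free hydroxyl marks the future O1 of the flavonol and the silyl ether the future O7.

17 ⇒ 11 + 12. This is the key disconnection: the bonds C8–C8a, C6–C7 and C4a–C8a of flavonol ring A are cut, and the whole ring is traced to a siloxyalkyne on chromanone C2 and the four-carbon ketene precursor 12. The alternative of adding a preformed phloroglucinol or flavonol nucleophile to a C2 electrophile would face both the C6/C8 ambiguity and the making of a quaternary diaryl ether carbon. The precursor is simpler by one ring and three C–C bonds. The forward reaction has to be regioselective at a very hindered alkyne under neutral conditions; C3 of 11 is a ketal carbon without hydrogen so that heating cannot open ring C.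

11 ⇒ 8 ⇒ 7. The O–C(sp) bond of the ynol ether and the C–Si bond of the alkyne are cut. A terminal alkyne can be oxidised to the ynolate and silylated on oxygen; the alternative of carrying an oxygenated alkyne through the earlier steps has no dependable counterpart. The ketone of 8 must stay out of the acetylide chemistry.

7 ⇒ 5. One of the two C3–O bonds is cut. The second oxygen is put on C3 by oxidising the enol ether at the moment C4 becomes a ketone, so that no intermediate ever has a hydrogen on C3 beside a C4 carbonyl. The alcohol used matches the ether already on O3, which keeps C3 achiral.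

5 ⇒ 2 + 3 and 2 ⇒ 1. The C2–C(sp) bond is cut. Perbenzylated kaempferol 2 is activated as the silyloxypyrylium ion 4 and alkynylated at C2 with CuI and a chiral bis(oxazoline) ligand. This is the only step that creates absolute configuration, and it uses the complete upper unit, including the C3 oxygen, as it comes from 1.

## Roads not taken

Alternative 1: Cut the C2–C8 bond last and make it with light. The two halves would first be joined through oxygen to give the 3-aryloxyflavone A1, with chromanone C3–O7 in place. Irradiation of A1 bound to a chiral Lewis acid would close the aryl vinyl ether by conrotatory 6π cyclisation onto the flavonol ring and, after a hydrogen shift, give the cis-fused dihydrofuran A2, which still has a hydrogen on C3.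
- Merits: both halves come from 1, every carbon is present before the key step, the cis fusion is inherent, and the sequence could be about half as long as the chosen one.
- Weak points: the excited enol ether can close onto C6 as well as C8, both being ortho to O7. Both halves of A1 absorb strongly, so excitation of uncomplexed substrate and of the flavonol part would compete with the Lewis-acid-bound enone and erode the enantioselectivity. A2 has the wrong oxidation state at C3: a tertiary C–H next to the ketone whose enolisation expels O1 and opens ring C, so the late hydroxylation endangers C2.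
- Comparison: in convergence and step count this road is better. The chosen plan sets against it a C8 attachment fixed by how ring A is built, a C2 centre made by a ground-state catalytic reaction, and a C3 that carries its second oxygen from step 3 onward.

Alternative 2: Cut O1–C2 of the chromanone. The carbinol A3, a furo-fused flavonol with the future ring B on the furan and a (2-hydroxyaryl)methanol on the neighbouring furan carbon, would be dehydrated by a chiral phosphoric acid to an ortho-quinone methide. Its oxa-6π electrocyclisation through the furan double bond would form O1–C2 and give the 2H-chromene A4, with C2 quaternary and a C3=C4 enol ether.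
- Merits: convergent, metal-free, and the C8/O7 attachment is settled when the furan is built on an intact flavonol.
- Weak points: the closure dearomatises the furan and is reversible, and the same reversible opening of the 2H-chromene would racemise A4 on warming or in light. The catalyst binds at the carbonyl end of the quinone methide while the stereocentre forms at the far terminus. Building the 3-arylfuran on a flavonol meets the C6/C8 question one stage earlier. A4 still needs oxygen at C3 and at C4.
- Comparison: probably somewhat shorter, but weaker where the stereocentre is made and kept. In the chosen route C2 is configurationally fixed from 7 onward, because C3 is sp3 and bears no hydrogen.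

Alternative 3: Cut C4a–C8a and build flavonol ring A by a biomimetic Claisen condensation. The precursor A5 is a cis-fused dihydrofuran whose enol ether carbon bears an ester (future C8a) and whose neighbour carries a masked triketide chain. Under base C4a would attack the ester, and enolisation would give A6 with a free 8a-hydroxyl, a 5-methyl ether and the benzyloxyacetyl group already on C4a.
- Merits: A6 is the closed analogue of 20, so the formylation, homologation and oxidation (steps 7–9) would be saved, and no heating is involved.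
- Weak points: A5 is harder to make than anything in the chosen route. It already contains both stereocentres, and the key step says nothing about their origin. The ester sits next to the quaternary C2 and is a poor electrophile. The chain can also close by aldol or O-acylation pathways, and base invites β-elimination.
- Comparison: this road is better in what the ring closure delivers. The chosen plan sets against it a precursor (11) reached in five steps from 1 with a defined source of chirality, and a regiochemistry that does not depend on which enolate attacks which carbonyl.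

Key step: step 6

Assumption: the sense of asymmetric induction in step 2 is not predicted here; the enantiomer of the bis(oxazoline) ligand that leads to the 2R series is the one used.

## Route

Step 1
Reactants: 1 kaempferol
Product: 2 3,5,7-tris(benzyloxy)-2-[4-(benzyloxy)phenyl]-4H-chromen-4-one
Conditions: BnBr (6 equiv), K2CO3, n-Bu4NI (cat.), DMF, 70 °C
Reagents that add atoms: benzyl bromide, BrCc1ccccc1
Why: Williamson etherification; the excess of alkylating agent and the temperature are chosen so that the hydrogen-bonded 5-OH is benzylated as well.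

Step 2
Reactants: 2 tetra-O-benzylkaempferol; 3 (trimethylsilyl)acetylene
Product: 5 (2R)-3,5,7-tris(benzyloxy)-2-[4-(benzyloxy)phenyl]-4-[(tert-butyldimethylsilyl)oxy]-2-[(trimethylsilyl)ethynyl]-2H-chromene, via silyloxypyrylium triflate 4 (not isolated)
Conditions: TBSOTf (1.2 equiv), CH2Cl2, 23 °C; then CuI (10 mol %), Ph-BOX (12 mol %, enantiomer giving 2R), i-Pr2NEt, 3, toluene, −40 °C; filtration through Et3N-deactivated silica
Reagents that add atoms: tert-butyldimethylsilyl trifluoromethanesulfonate, CC(C)(C)[Si](C)(C)OS(=O)(=O)C(F)(F)F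
Why: Copper-catalysed enantioselective alkynylation of a 4-silyloxybenzopyrylium ion (conjugate alkynylation of a chromone): a chiral bis(oxazoline) complex of the monovalent copper acetylide adds to C2 of planar 4 and the ligand selects the face, which sets C2 (2R). The product keeps the C3 oxygen and the C3=C4 enol ether needed for step 3.

Step 3
Reactants: 5 silyl enol ether
Product: 7 (2R)-3,3,5,7-tetrakis(benzyloxy)-2-[4-(benzyloxy)phenyl]-2-[(trimethylsilyl)ethynyl]chroman-4-one, via bromo ketone 6 (not isolated)
Conditions: NBS (1.0 equiv), BnOH (5 equiv), CH2Cl2, −78 °C, dark; then AgOTf, 2,6-lutidine, −78 → −20 °C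
Reagents that add atoms: benzyl alcohol, OCc1ccccc1
Why: Bromination of the silyl enol ether at C3 followed by Koenigs–Knorr-type silver-assisted alcoholysis of the tertiary α-bromo ether 6, as with glycosyl halides that carry a neighbouring carbonyl. Both C3 epimers of 6 give the same achiral ketal carbon, and at −78 °C the enol ether should outcompete the alkoxyarenes for bromine. 5 is used cold and in the dark because 2H-chromenes can open reversibly.

Step 4
Reactants: 7 silylalkyne ketal
Product: 8 (2S)-3,3,5,7-tetrakis(benzyloxy)-2-[4-(benzyloxy)phenyl]-2-ethynylchroman-4-one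
Conditions: K2CO3 (0.2 equiv), MeOH/THF, 0 °C
Reagents that add atoms: none
Why: Base-catalysed protodesilylation of an alkynylsilane; the ketone has no α-hydrogen, so neither enolisation nor β-elimination of O1 is possible (the descriptor changes only because ethynyl ranks below aryl).

Step 5
Reactants: 8 terminal alkyne
Product: 11 (2R)-3,3,5,7-tetrakis(benzyloxy)-2-[4-(benzyloxy)phenyl]-2-{[(triisopropylsilyl)oxy]ethynyl}chroman-4-one, via lithium acetylide 9 (not isolated), via lithium ynolate 10 (not isolated)
Conditions: LiN(SiMe3)2, THF, −78 °C; LiOO-t-Bu (from t-BuOOH and LiN(SiMe3)2), −78 → 0 °C; TIPSOTf, −78 °C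
Reagents that add atoms: tert-butyl hydroperoxide, CC(C)(C)OO; triisopropylsilyl trifluoromethanesulfonate, CC(C)[Si](OS(=O)(=O)C(F)(F)F)(C(C)C)C(C)C
Why: Oxidation of a lithium acetylide with lithium tert-butyl peroxide to the ynolate and O-silylation with a bulky silyl triflate, the standard entry to triisopropylsiloxyalkynes. The C4 ketone is non-enolisable, flanked by the ketal carbon and the 5-benzyloxy group and deactivated by the trioxygenated ring, which should keep it from reacting with 9 and 10 at low temperature.

Step 6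
Reactants: 11 siloxyalkyne; 12 3-ethoxycyclobut-2-en-1-one
Product: 17 (2R)-3,3,5,7-tetrakis(benzyloxy)-2-[4-(benzyloxy)phenyl]-2-{4-ethoxy-2-hydroxy-6-[(triisopropylsilyl)oxy]phenyl}chroman-4-one, via ethoxyvinylketene 13 (not isolated), via vinylcyclobutenone 14 (not isolated), via dienylketene 15 (not isolated), via cyclohexadienone 16 (not isolated)
Conditions: 12 (2.5 equiv, in portions), toluene, 80 °C, then 110 °C
Reagents that add atoms: none
Why: Danheiser benzannulation: thermal 4π electrocyclic opening of 12 gives ethoxyvinylketene 13. Its ketene C=C adds (2+2) to the siloxyalkyne with the polarity of a ketene–ynol ether pair: the carbonyl carbon bonds to the alkyne carbon on chromanone C2 (future C8–C8a) and the α-carbon to the siloxy carbon (future C6–C7), giving 14. 14 opens (4π) to dienylketene 15, which closes the six-membered ring by thermal disrotatory 6π electrocyclisation (future C4a–C8a) to 16 and tautomerises to phenol 17. The closest known reaction is the benzannulation of cyclobutenones with triisopropylsiloxyalkynes to resorcinol monosilyl ethers; new here is only the fully substituted carbon on the alkyne. No stereocentre is formed, and C2 is safe because the medium is neutral and aprotic and C3 is sp3 without hydrogen, so neither enolisation nor electrocyclic opening of ring C is possible. The selectivity needed is regiochemical (C8 between the two new oxygens, ethoxy para to it) and is secured by the donor oxygen of the ynol ether and the position of the ethoxy group in 12. An excess of 12 offsets ketene lost to dimerisation or to acylation of 17.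

Step 7
Reactants: 17 phenol
Product: 18 (2R)-3,3,5,7-tetrakis(benzyloxy)-2-[4-(benzyloxy)phenyl]-2-{4-ethoxy-3-formyl-2-hydroxy-6-[(triisopropylsilyl)oxy]phenyl}chroman-4-one
Conditions: MgCl2, Et3N, (CH2O)n, THF, reflux
Reagents that add atoms: paraformaldehyde (formaldehyde), C=O
Why: Casnati–Skattebøl ortho-formylation through the magnesium phenoxide, with a second formaldehyde as hydride acceptor. The only free ortho position is C4a, between OH and OEt, as in the formylation of 3,5-dialkoxyphenols; the α-keto ketal is not ionised by this weak Lewis acid in the presence of amine.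

Step 8
Reactants: 18 salicylaldehyde
Product: 19 (2R)-3,3,5,7-tetrakis(benzyloxy)-2-[4-(benzyloxy)phenyl]-2-{3-[2-(benzyloxy)-1-hydroxyethyl]-4-ethoxy-2-hydroxy-6-[(triisopropylsilyl)oxy]phenyl}chroman-4-one (both carbinol epimers)
Conditions: LiN(SiMe3)2 (1.05 equiv), THF, −78 °C; then BnOCH2Li (from Bu3SnCH2OBn and n-BuLi, 1.5 equiv), −78 °C; aq. NH4Cl
Reagents that add atoms: tributyl[(benzyloxy)methyl]stannane, CCCC[Sn](CCCC)(CCCC)COCc1ccccc1
Why: Addition of an α-alkoxymethyllithium, made by tin–lithium exchange, to an aldehyde after deprotonation of the phenol. The chromanone ketone is neopentyl on both sides and should not compete at −78 °C; the new carbinol centre is removed in step 9.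

Step 9
Reactants: 19 benzylic alcohol
Product: 20 (2R)-3,3,5,7-tetrakis(benzyloxy)-2-[4-(benzyloxy)phenyl]-2-{3-[(benzyloxy)acetyl]-4-ethoxy-2-hydroxy-6-[(triisopropylsilyl)oxy]phenyl}chroman-4-one
Conditions: MnO2 (excess), CH2Cl2, 23 °C
Reagents that add atoms: none
Why: MnO2 oxidation of a benzylic alcohol to the aryl ketone; the reagent is neutral and heterogeneous and leaves benzyl ethers, silyl ether and ketal alone.

Step 10
Reactants: 20 ortho-hydroxyaryl ketone; 21 4-(benzyloxy)benzoyl chloride
Product: 23 (2R)-3,3,5,7-tetrakis(benzyloxy)-2-[4-(benzyloxy)phenyl]-2-{3-(benzyloxy)-2-[4-(benzyloxy)phenyl]-5-ethoxy-4-oxo-7-[(triisopropylsilyl)oxy]-4H-chromen-8-yl}chroman-4-one, via β-diketone 22 (not isolated)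
Conditions: LiN(SiMe3)2 (3.3 equiv), THF, −78 °C; 21, −78 → 0 °C; aq. NH4Cl; then TsOH·H2O (0.1 equiv), toluene, 60 °C
Reagents that add atoms: none
Why: Baker–Venkataraman flavone synthesis in its dianion variant: the phenoxide–enolate of 20 is aroylated to diketone 22, whose hemiketal dehydrates under mild acid to the 3-benzyloxyflavone. The acid is kept catalytic so that the α-keto ketal, which ionises only under forcing conditions, stays closed and O8a ends up in the pyranone.

Step 11
Reactants: 23 silyl ether
Product: 24 (2R)-3,3,5,7-tetrakis(benzyloxy)-2-[4-(benzyloxy)phenyl]-2-{3-(benzyloxy)-2-[4-(benzyloxy)phenyl]-5-ethoxy-7-hydroxy-4-oxo-4H-chromen-8-yl}chroman-4-one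
Conditions: n-Bu4NF, THF, 0 °C; aq. NH4Cl
Reagents that add atoms: none
Why: Fluoride cleavage of an aryl silyl ether; ketal, benzyl ethers and the flavone are inert to fluoride.

Step 12
Reactants: 24 protected bis-flavonoid
Product: 26 the target (2R,3S cis-fused hemiketal; chromanone C2 bonded to kaempferol C8; chromanone C3 bonded to kaempferol O7), via open chromanedione 25 (not isolated)
Conditions: BCl3 (excess), C6HMe5, CH2Cl2, −78 → 0 °C; MeOH, then H2O
Reagents that add atoms: none
Why: Debenzylation by BCl3 with pentamethylbenzene as benzyl-cation scavenger removes the seven benzyl groups, and on warming the boron chelate at the flavonol C4 carbonyl removes the peri ethyl group as chloroethane. Work-up hydrolyses the borates, and the freed 3,4-dione 25 is trapped by the neighbouring O7–H at C3, the more electrophilic carbonyl because C4 is conjugated to the phloroglucinol ring and hydrogen-bonded to the 5-OH. Only the cis-fused hemiketal is possible, so C2 sets C3 (3S).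

## Compound list

1 | kaempferol, 3,5,7-trihydroxy-2-(4-hydroxyphenyl)-4H-chromen-4-one | O=c1c(O)c(-c2ccc(O)cc2)oc2cc(O)cc(O)c12 | starting material
2 | 3,5,7-tris(benzyloxy)-2-[4-(benzyloxy)phenyl]-4H-chromen-4-one | O=c1c(OCc9ccccc9)c(-c2ccc(OCc9ccccc9)cc2)oc2cc(OCc9ccccc9)cc(OCc9ccccc9)c12 | intermediate
3 | (trimethylsilyl)acetylene | C#C[Si](C)(C)C | starting material
4 | 3,5,7-tris(benzyloxy)-2-[4-(benzyloxy)phenyl]-4-[(tert-butyldimethylsilyl)oxy]chromenylium trifluoromethanesulfonate | CC(C)(C)[Si](C)(C)Oc1c(OCc9ccccc9)c(-c2ccc(OCc9ccccc9)cc2)[o+]c2cc(OCc9ccccc9)cc(OCc9ccccc9)c12.[O-]S(=O)(=O)C(F)(F)F | intermediate (not isolated)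
5 | (2R)-3,5,7-tris(benzyloxy)-2-[4-(benzyloxy)phenyl]-4-[(tert-butyldimethylsilyl)oxy]-2-[(trimethylsilyl)ethynyl]-2H-chromene | CC(C)(C)[Si](C)(C)OC1=C(OCc9ccccc9)[C@@](c2ccc(OCc9ccccc9)cc2)(C#C[Si](C)(C)C)Oc2cc(OCc9ccccc9)cc(OCc9ccccc9)c12 | intermediate
6 | (2R)-3,5,7-tris(benzyloxy)-2-[4-(benzyloxy)phenyl]-3-bromo-2-[(trimethylsilyl)ethynyl]chroman-4-one, both C3 epimers | O=C1c2c(OCc9ccccc9)cc(OCc9ccccc9)cc2O[C@](c2ccc(OCc9ccccc9)cc2)(C#C[Si](C)(C)C)C1(Br)OCc9ccccc9 | intermediate (not isolated)
7 | (2R)-3,3,5,7-tetrakis(benzyloxy)-2-[4-(benzyloxy)phenyl]-2-[(trimethylsilyl)ethynyl]chroman-4-one | O=C1c2c(OCc9ccccc9)cc(OCc9ccccc9)cc2O[C@](c2ccc(OCc9ccccc9)cc2)(C#C[Si](C)(C)C)C1(OCc9ccccc9)OCc9ccccc9 | intermediate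
8 | (2S)-3,3,5,7-tetrakis(benzyloxy)-2-[4-(benzyloxy)phenyl]-2-ethynylchroman-4-one | O=C1c2c(OCc9ccccc9)cc(OCc9ccccc9)cc2O[C@](c2ccc(OCc9ccccc9)cc2)(C#C)C1(OCc9ccccc9)OCc9ccccc9 | intermediate
9 | lithium acetylide of 8 | O=C1c2c(OCc9ccccc9)cc(OCc9ccccc9)cc2O[C@](c2ccc(OCc9ccccc9)cc2)(C#C[Li])C1(OCc9ccccc9)OCc9ccccc9 | intermediate (not isolated)
10 | lithium ynolate derived from 8 (C≡C–OLi on C2) | O=C1c2c(OCc9ccccc9)cc(OCc9ccccc9)cc2O[C@](c2ccc(OCc9ccccc9)cc2)(C#CO[Li])C1(OCc9ccccc9)OCc9ccccc9 | intermediate (not isolated)
11 | (2R)-3,3,5,7-tetrakis(benzyloxy)-2-[4-(benzyloxy)phenyl]-2-{[(triisopropylsilyl)oxy]ethynyl}chroman-4-one | O=C1c2c(OCc9ccccc9)cc(OCc9ccccc9)cc2O[C@](c2ccc(OCc9ccccc9)cc2)(C#CO[Si](C(C)C)(C(C)C)C(C)C)C1(OCc9ccccc9)OCc9ccccc9 | intermediate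
12 | 3-ethoxycyclobut-2-en-1-one | CCOC1=CC(=O)C1 | starting material
13 | 3-ethoxybuta-1,3-dien-1-one (ethoxyvinylketene) | C=C(OCC)C=C=O | intermediate (not isolated)
14 | 4-(1-ethoxyvinyl)-3-[(triisopropylsilyl)oxy]cyclobut-2-en-1-one bearing the chromanone C2 of 11 on its C2, both epimers at the ring CH | O=C1c2c(OCc9ccccc9)cc(OCc9ccccc9)cc2O[C@](c2ccc(OCc9ccccc9)cc2)(C2=C(O[Si](C(C)C)(C(C)C)C(C)C)C(C(=C)OCC)C2=O)C1(OCc9ccccc9)OCc9ccccc9 | intermediate (not isolated)
15 | 5-ethoxy-3-[(triisopropylsilyl)oxy]hexa-1,3,5-trien-1-one bearing the chromanone C2 on its C2, ketene and ethoxyvinyl groups cis on the central double bond | O=C1c2c(OCc9ccccc9)cc(OCc9ccccc9)cc2O[C@](c2ccc(OCc9ccccc9)cc2)(C(=C=O)/C(O[Si](C(C)C)(C(C)C)C(C)C)=C\C(=C)OCC)C1(OCc9ccccc9)OCc9ccccc9 | intermediate (not isolated)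
16 | 5-ethoxy-3-[(triisopropylsilyl)oxy]cyclohexa-2,4-dien-1-one bearing the chromanone C2 on its C2 | O=C1c2c(OCc9ccccc9)cc(OCc9ccccc9)cc2O[C@](c2ccc(OCc9ccccc9)cc2)(C2=C(O[Si](C(C)C)(C(C)C)C(C)C)C=C(OCC)CC2=O)C1(OCc9ccccc9)OCc9ccccc9 | intermediate (not isolated)
17 | (2R)-3,3,5,7-tetrakis(benzyloxy)-2-[4-(benzyloxy)phenyl]-2-{4-ethoxy-2-hydroxy-6-[(triisopropylsilyl)oxy]phenyl}chroman-4-one | O=C1c2c(OCc9ccccc9)cc(OCc9ccccc9)cc2O[C@](c2ccc(OCc9ccccc9)cc2)(c2c(O)cc(OCC)cc2O[Si](C(C)C)(C(C)C)C(C)C)C1(OCc9ccccc9)OCc9ccccc9 | intermediate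
18 | (2R)-3,3,5,7-tetrakis(benzyloxy)-2-[4-(benzyloxy)phenyl]-2-{4-ethoxy-3-formyl-2-hydroxy-6-[(triisopropylsilyl)oxy]phenyl}chroman-4-one | O=C1c2c(OCc9ccccc9)cc(OCc9ccccc9)cc2O[C@](c2ccc(OCc9ccccc9)cc2)(c2c(O)c(C=O)c(OCC)cc2O[Si](C(C)C)(C(C)C)C(C)C)C1(OCc9ccccc9)OCc9ccccc9 | intermediate
19 | (2R)-3,3,5,7-tetrakis(benzyloxy)-2-[4-(benzyloxy)phenyl]-2-{3-[2-(benzyloxy)-1-hydroxyethyl]-4-ethoxy-2-hydroxy-6-[(triisopropylsilyl)oxy]phenyl}chroman-4-one, both carbinol epimers | O=C1c2c(OCc9ccccc9)cc(OCc9ccccc9)cc2O[C@](c2ccc(OCc9ccccc9)cc2)(c2c(O)c(C(O)COCc9ccccc9)c(OCC)cc2O[Si](C(C)C)(C(C)C)C(C)C)C1(OCc9ccccc9)OCc9ccccc9 | intermediate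
20 | (2R)-3,3,5,7-tetrakis(benzyloxy)-2-[4-(benzyloxy)phenyl]-2-{3-[(benzyloxy)acetyl]-4-ethoxy-2-hydroxy-6-[(triisopropylsilyl)oxy]phenyl}chroman-4-one | O=C1c2c(OCc9ccccc9)cc(OCc9ccccc9)cc2O[C@](c2ccc(OCc9ccccc9)cc2)(c2c(O)c(C(=O)COCc9ccccc9)c(OCC)cc2O[Si](C(C)C)(C(C)C)C(C)C)C1(OCc9ccccc9)OCc9ccccc9 | intermediate
21 | 4-(benzyloxy)benzoyl chloride | O=C(Cl)c1ccc(OCc9ccccc9)cc1 | starting material
22 | (2R)-3,3,5,7-tetrakis(benzyloxy)-2-[4-(benzyloxy)phenyl]-2-{3-[2-(benzyloxy)-3-[4-(benzyloxy)phenyl]-3-oxopropanoyl]-4-ethoxy-2-hydroxy-6-[(triisopropylsilyl)oxy]phenyl}chroman-4-one | O=C1c2c(OCc9ccccc9)cc(OCc9ccccc9)cc2O[C@](c2ccc(OCc9ccccc9)cc2)(c2c(O)c(C(=O)C(OCc9ccccc9)C(=O)c3ccc(OCc9ccccc9)cc3)c(OCC)cc2O[Si](C(C)C)(C(C)C)C(C)C)C1(OCc9ccccc9)OCc9ccccc9 | intermediate (not isolated)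
23 | (2R)-3,3,5,7-tetrakis(benzyloxy)-2-[4-(benzyloxy)phenyl]-2-{3-(benzyloxy)-2-[4-(benzyloxy)phenyl]-5-ethoxy-4-oxo-7-[(triisopropylsilyl)oxy]-4H-chromen-8-yl}chroman-4-one | O=C1c2c(OCc9ccccc9)cc(OCc9ccccc9)cc2O[C@](c2ccc(OCc9ccccc9)cc2)(c2c(O[Si](C(C)C)(C(C)C)C(C)C)cc(OCC)c3c(=O)c(OCc9ccccc9)c(-c4ccc(OCc9ccccc9)cc4)oc23)C1(OCc9ccccc9)OCc9ccccc9 | intermediate
24 | (2R)-3,3,5,7-tetrakis(benzyloxy)-2-[4-(benzyloxy)phenyl]-2-{3-(benzyloxy)-2-[4-(benzyloxy)phenyl]-5-ethoxy-7-hydroxy-4-oxo-4H-chromen-8-yl}chroman-4-one | O=C1c2c(OCc9ccccc9)cc(OCc9ccccc9)cc2O[C@](c2ccc(OCc9ccccc9)cc2)(c2c(O)cc(OCC)c3c(=O)c(OCc9ccccc9)c(-c4ccc(OCc9ccccc9)cc4)oc23)C1(OCc9ccccc9)OCc9ccccc9 | intermediate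
25 | (2R)-5,7-dihydroxy-2-(4-hydroxyphenyl)-2-[3,5,7-trihydroxy-2-(4-hydroxyphenyl)-4-oxo-4H-chromen-8-yl]chromane-3,4-dione (open form) | O=C1c2c(O)cc(O)cc2O[C@](c2ccc(O)cc2)(c2c(O)cc(O)c3c(=O)c(O)c(-c4ccc(O)cc4)oc23)C1=O | intermediate (not isolated)
26 | CNP0314633.1, (2R,3S) cis-fused hemiketal: 3,5,7-trihydroxy-2-(4-hydroxyphenyl)chroman-4-one with C2 bonded to C8 and C3 bonded to O7 of kaempferol | O=C1c2c(O)cc(O)cc2O[C@]2(c3ccc(O)cc3)c3c(cc(O)c4c(=O)c(O)c(-c5ccc(O)cc5)oc34)O[C@]12O | target

## Step count and risks

Total step count: 12. Longest linear sequence: 12 steps (1 → 26); 3, 12 and 21 are purchased and enter directly.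

Least certain steps:

Step 6 (key step). The alkyne carbon that must bond to the ketene sits on a quaternary carbon next to a ketal carbon, so the cycloaddition may be slower than dimerisation of the ketene, acylation of the product phenol, or thermal loss of 11 by ionisation of the C2–O1 bond (the ynol ether stabilises a propargylic cation). Fallback: setting out from 11, ketene 13 is generated at ambient temperature by 1,4-dehydrochlorination of (2E)-3-ethoxybut-2-enoyl chloride F1 with Et3N, added slowly to 11 in CH2Cl2. The cycloaddition to 14 is then complete before any heating, and 14 is warmed to 80 °C only for its rearrangement. The sequence comes back to the route at 17.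

Step 2. The pyrylium ion 4 is stabilised by three alkoxyaryl donors and shielded at C2 by the aryl and 3-benzyloxy groups, so addition of the copper acetylide may be slow or poorly face-selective, and silyl transfer to the acetylide may compete. Fallback: setting out from 2, preformed 4 is treated with stoichiometric [(trimethylsilyl)ethynyl]zinc bromide (from 3, n-BuLi and ZnBr2), a silyl-triflate-promoted conjugate alkynylation, to give racemic enol ether F2. The conditions of step 3 convert it into the racemic ketal F3, and preparative HPLC on a chiral stationary phase gives the 2R enantiomer, at which point the route is rejoined at 7.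

Step 5. Acetylide 9 or ynolate 10 may add to the C4 ketone of a second molecule, or the peroxide may attack that ketone, during the hours the oxidation needs; C-silylation of 10 is a lesser concern with the bulky triflate. Fallback: setting out from 8, the ketone is reduced (LiBH4, THF) to the carbinol F4, (2S)-3,3,5,7-tetrakis(benzyloxy)-2-[4-(benzyloxy)phenyl]-2-ethynylchroman-4-ol. The ynolate sequence is run on its lithium alkoxide with one equivalent of TIPSOTf at −78 °C, where the ynolate oxygen should be silylated ahead of the hindered secondary alkoxide, to give the siloxyalkyne carbinol F5, and MnO2 oxidation of the benzylic alcohol returns to the route at 11.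

Step 3. Bromination may spill over onto the alkoxyarenes, and the α-keto oxocarbenium ion formed from 6 may lose a benzyl cation to give the 3,4-dione instead of being captured by the hindered alcohol. Fallback: setting out from 5, Rubottom oxidation with dimethyldioxirane and work-up with aqueous HF in MeCN accepts that loss and gives the 3,4-dione F6. Ketalisation of its more electrophilic C3 carbonyl with BnOSiMe3 and catalytic TMSOTf returns to the route at 7.

Step 12. Cleavage of the ethyl ether needs warmer conditions than debenzylation and may stay incomplete, while longer exposure to BCl3 risks ionisation of C2–O1 and C-benzylation of the phloroglucinol rings. Fallback: setting out from 24, hydrogenolysis (H2, Pd(OH)2/C, THF/MeOH) removes the seven benzyl groups under neutral conditions and lets the hemiketal close, giving the 5-O-ethyl ether of the target F7. Chelation-controlled de-ethylation with MgI2·OEt2 then gives 26.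

Further compounds
F1 | step 6 | (2E)-3-ethoxybut-2-enoyl chloride | CCO/C(C)=C/C(=O)Cl
F2 | step 2 | racemic 3,5,7-tris(benzyloxy)-2-[4-(benzyloxy)phenyl]-4-[(tert-butyldimethylsilyl)oxy]-2-[(trimethylsilyl)ethynyl]-2H-chromene | CC(C)(C)[Si](C)(C)OC1=C(OCc9ccccc9)C(c2ccc(OCc9ccccc9)cc2)(C#C[Si](C)(C)C)Oc2cc(OCc9ccccc9)cc(OCc9ccccc9)c12
F3 | step 2 | racemic 3,3,5,7-tetrakis(benzyloxy)-2-[4-(benzyloxy)phenyl]-2-[(trimethylsilyl)ethynyl]chroman-4-one | O=C1c2c(OCc9ccccc9)cc(OCc9ccccc9)cc2OC(c2ccc(OCc9ccccc9)cc2)(C#C[Si](C)(C)C)C1(OCc9ccccc9)OCc9ccccc9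
F4 | step 5 | (2S)-3,3,5,7-tetrakis(benzyloxy)-2-[4-(benzyloxy)phenyl]-2-ethynylchroman-4-ol, both C4 epimers | OC1c2c(OCc9ccccc9)cc(OCc9ccccc9)cc2O[C@](c2ccc(OCc9ccccc9)cc2)(C#C)C1(OCc9ccccc9)OCc9ccccc9
F5 | step 5 | (2R)-3,3,5,7-tetrakis(benzyloxy)-2-[4-(benzyloxy)phenyl]-2-{[(triisopropylsilyl)oxy]ethynyl}chroman-4-ol, both C4 epimers | OC1c2c(OCc9ccccc9)cc(OCc9ccccc9)cc2O[C@](c2ccc(OCc9ccccc9)cc2)(C#CO[Si](C(C)C)(C(C)C)C(C)C)C1(OCc9ccccc9)OCc9ccccc9
F6 | step 3 | (2R)-5,7-bis(benzyloxy)-2-[4-(benzyloxy)phenyl]-2-[(trimethylsilyl)ethynyl]chromane-3,4-dione | O=C1c2c(OCc9ccccc9)cc(OCc9ccccc9)cc2O[C@](c2ccc(OCc9ccccc9)cc2)(C#C[Si](C)(C)C)C1=O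
F7 | step 12 | (2R,3S) 5-O-ethyl ether of the target (ethoxy on flavonol C5, all other hydroxyls free, hemiketal closed) | O=C1c2c(O)cc(O)cc2O[C@]2(c3ccc(O)cc3)c3c(cc(OCC)c4c(=O)c(O)c(-c5ccc(O)cc5)oc34)O[C@]12O
A1 | alternative 1 | 5,7-bis(benzyloxy)-2-[4-(benzyloxy)phenyl]-3-({3,5-bis(benzyloxy)-2-[4-(benzyloxy)phenyl]-4-oxo-4H-chromen-7-yl}oxy)-4H-chromen-4-one | O=c1c(Oc2cc(OCc9ccccc9)c3c(=O)c(OCc9ccccc9)c(-c4ccc(OCc9ccccc9)cc4)oc3c2)c(-c2ccc(OCc9ccccc9)cc2)oc2cc(OCc9ccccc9)cc(OCc9ccccc9)c12
A2 | alternative 1 | hexa-O-benzyl 3-deoxy target, cis-fused dihydrofuran with hydrogen on chromanone C3 | O=C1c2c(OCc9ccccc9)cc(OCc9ccccc9)cc2O[C@]2(c3ccc(OCc9ccccc9)cc3)c3c(cc(OCc9ccccc9)c4c(=O)c(OCc9ccccc9)c(-c5ccc(OCc9ccccc9)cc5)oc34)O[C@H]12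
A3 | alternative 2 | [2-hydroxy-4,6-bis(benzyloxy)phenyl](furan-2-yl)methanol in which the furan is fused to C7–C8 of 3,5-bis(benzyloxy)-2-[4-(benzyloxy)phenyl]chromen-4-one (oxygen on C7) and bears 4-(benzyloxy)phenyl on its C3 | OC(c1c(O)cc(OCc9ccccc9)cc1OCc9ccccc9)c1oc2cc(OCc9ccccc9)c3c(=O)c(OCc9ccccc9)c(-c4ccc(OCc9ccccc9)cc4)oc3c2c1-c1ccc(OCc9ccccc9)cc1
A4 | alternative 2 | hexa-O-benzyl 2H-chromene with quaternary C2 and a C3=C4 enol ether double bond | C1=C2Oc3cc(OCc9ccccc9)c4c(=O)c(OCc9ccccc9)c(-c5ccc(OCc9ccccc9)cc5)oc4c3[C@@]2(c3ccc(OCc9ccccc9)cc3)Oc2cc(OCc9ccccc9)cc(OCc9ccccc9)c12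
A5 | alternative 3 | cis-fused dihydrofuran on chromanone C2–C3 (3-benzyloxy ketal) bearing a methyl ester on the enol ether carbon next to C2 and a 5-(benzyloxy)-2-methoxy-4-oxopent-1-enyl chain on the oxygen-bearing carbon | O=C1c2c(OCc9ccccc9)cc(OCc9ccccc9)cc2O[C@]2(c3ccc(OCc9ccccc9)cc3)C(C(=O)OC)=C(C=C(OC)CC(=O)COCc9ccccc9)O[C@]12OCc9ccccc9
A6 | alternative 3 | tetracyclic core with flavonol ring A formed: free 8a-hydroxyl, 5-methyl ether, benzyloxyacetyl group on C4a, 3-benzyl ketal | O=C1c2c(OCc9ccccc9)cc(OCc9ccccc9)cc2O[C@]2(c3ccc(OCc9ccccc9)cc3)c3c(cc(OC)c(C(=O)COCc9ccccc9)c3O)O[C@]12OCc9ccccc9
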